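**Plan**

- Retrosynthesis: after ester cleavage and desulfonylation, the first skeletal cut is C6′–C7′ of the nine-membered ring (allylic alkylation). Then come C3′–C4′ (lactone enolate alkylation), C12–C4′ and C15–C5′ of the cyclohexene (Diels–Alder), and C1′–C9′ and C10′–C11′ of the cyclobutane ([2+2]).
- Forward: trans-communic acid is turned into a 14-silyloxy labdatriene; cycloaddition to a chiral butenolide builds the cyclohexene first; the separately made cyclobutane arm is joined at C4′; the nine-membered ring is closed last.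
- Enabling feature: in the nine-membered ring the exocyclic-methylene carbon C8′ is the centre of the allyl triad C7′–C8′–C15′. Its two CH2 ends are interchangeable, so attack by C6′ at either end gives the same ring with the methylene already in place.
- Stereochemistry: C4, C5, C9 and C10 come from trans-communic acid. C12 and C5′ come from endo addition anti to the menthyloxy group of the (5S)-butenolide. Quaternary C4′ comes from convex-face alkylation of the cis-fused lactone, C1′ from the catalyst-controlled [2+2], and C9′ from hydroxyl-directed hydrogenation.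

Key step: step 22

Remark: compounds 1, 4, 7 (the d-menthol-derived antipode of the usual l-menthyloxybutenolide), 11 and 13 are taken as purchasable.
Remark: the sense of induction of the oxazaborolidine·AlBr3 catalyst in step 10 is assumed as drawn; if the (S)-catalyst gave the antipode of 15, the (R)-catalyst would be used with no other change.
Remark on names: primed locants follow caryophyllane numbering of 35 and unprimed ones labdane numbering. LabCH2 is the [(1S,4aR,5S,8aR)-5-(methoxycarbonyl)-5,8a-dimethyl-2-methylidenedecahydronaphthalen-1-yl]methyl group (C11 plus the decalin). MenO is (1S,2R,5S)-menthyloxy.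

**Route**

Step 1
Reactants: 1 trans-communic acid
Product: 2 methyl trans-communate
Conditions: MeI, K2CO3, DMF, rt
Reagents that add atoms: iodomethane, CI
Why: Carboxylate O-alkylation (SN2 at methyl) esterifies the axial neopentyl C19 acid, which resists Fischer esterification, and leaves the diene untouched.

Step 2
Reactants: 2 methyl trans-communate
Product: 3 methyl 12-oxo-13,14,15,16-tetranorlabd-8(17)-en-19-oate
Conditions: O3 (1.0 equiv), pyridine, CH2Cl2, −78 °C
Reagents that add atoms: ozone, [O-][O+]=O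
Why: Chemoselective ozonolysis (pyridine-promoted reductive variant): with ozone as the limiting reagent the trisubstituted, most electron-rich C12=C13 bond should be cleaved before the terminal vinyl group and the hindered exocyclic C8=C17 bond, giving the C12 aldehyde directly.

Step 3
Reactants: 3 methyl 12-oxo-13,14,15,16-tetranorlabd-8(17)-en-19-oate; 4 3-(triphenylphosphoranylidene)butan-2-one
Product: 5 methyl (12E)-14-oxolabda-8(17),12-dien-19-oate
Conditions: PhMe, 90 °C
Reagents that add atoms: none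
Why: Wittig olefination with a stabilised α-methyl ylide should give the (E)-trisubstituted enone (acyl group trans to C11), the geometry that later places C11 as the outside substituent of the diene.

Step 4
Reactants: 5 methyl (12E)-14-oxolabda-8(17),12-dien-19-oate
Product: 6 methyl (12E)-14-(triethylsilyloxy)labda-8(17),12,14-trien-19-oate
Conditions: Et3SiOTf, Et3N, CH2Cl2, −78 → 0 °C
Reagents that add atoms: triethylsilyl trifluoromethanesulfonate, CC[Si](CC)(CC)OS(=O)(=O)C(F)(F)F
Why: Soft enolisation of the methyl ketone (O-silylation, then α′-deprotonation by Et3N) gives the cross-conjugated 2-silyloxydiene with the C12=C13 geometry unchanged.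

Step 5
Reactants: 6 methyl (12E)-14-(triethylsilyloxy)labda-8(17),12,14-trien-19-oate; 7 (5S)-5-MenO-furan-2(5H)-one
Product: 8 (3S)-3-(MenO)-6-methyl-7-(LabCH2)-5-(triethylsilyloxy)-3a,4,7,7a-tetrahydro-2-benzofuran-1(3H)-one (cis-fused; H-3a/H-7a/H-7 and 3-OMen on one face)
Conditions: PhMe, BHT (cat.), 110 °C, sealed tube
Reagents that add atoms: none
Why: Thermal normal-demand Diels–Alder reaction: the silyloxy group makes C15 the nucleophilic terminus so that it bonds to the butenolide β-carbon (C5′) and C12 bonds to C4′, endo addition puts the C11 arm cis to the lactone, and approach anti to the menthyloxy group of the (5S)-acetal sets C12, C4′ and C5′ in the absolute sense of the target.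

Step 6
Reactants: 8 silyl enol ether adduct
Product: 9 (3S)-3-(MenO)-6-methyl-7-(LabCH2)-5-(trifluoromethanesulfonyloxy)-3a,4,7,7a-tetrahydro-2-benzofuran-1(3H)-one (configuration as 8)
Conditions: CsF, PhNTf2, DME, rt
Reagents that add atoms: N-phenylbis(trifluoromethanesulfonimide), O=S(=O)(N(c1ccccc1)S(=O)(=O)C(F)(F)F)C(F)(F)F
Why: Fluoride cleaves the silyl enol ether in the presence of PhNTf2, so the regiodefined enolate is triflated on oxygen before it can equilibrate (silyl enol ether to enol triflate exchange), fixing the double bond at C13=C14.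

Step 7
Reactants: 9 enol triflate
Product: 10 (3S)-3-(MenO)-6-methyl-7-(LabCH2)-3a,4,7,7a-tetrahydro-2-benzofuran-1(3H)-one (configuration as 8)
Conditions: Pd(OAc)2, PPh3, HCO2H, Et3N, DMF, 60 °C
Reagents that add atoms: none
Why: Palladium-catalysed formate reduction of the enol triflate (oxidative addition to zerovalent palladium, formate exchange, decarboxylation, C–H reductive elimination) replaces OTf by H and leaves the C13=C14 alkene; no stereocentre is involved.

Step 8
Reactants: 11 4-methylpent-3-en-1-ol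
Product: 12 tert-butyl(dimethyl)[(4-methylpent-3-en-1-yl)oxy]silane
Conditions: tBuMe2SiCl, imidazole, CH2Cl2, rt
Reagents that add atoms: tert-butyl(chloro)dimethylsilane, CC(C)(C)[Si](C)(C)Cl
Why: Standard silylation masks the hydroxyl against the Lewis acid of step 10.

Step 9
Reactants: 13 buta-2,3-dienoic acid
Product: 14 2,2,2-trifluoroethyl buta-2,3-dienoate
Conditions: CF3CH2OH, DCC, DMAP (cat.), CH2Cl2, 0 °C
Reagents that add atoms: 2,2,2-trifluoroethanol, OCC(F)(F)F
Why: Steglich esterification gives the electron-poor trifluoroethyl allenoate that is reactive enough under chiral Lewis-acid activation.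

Step 10
Reactants: 12 tert-butyl(dimethyl)[(4-methylpent-3-en-1-yl)oxy]silane; 14 2,2,2-trifluoroethyl buta-2,3-dienoate
Product: 15 2,2,2-trifluoroethyl 2-[(2S)-2-(2-{[tert-butyl(dimethyl)silyl]oxy}ethyl)-3,3-dimethylcyclobutylidene]acetate
Conditions: (S)-1-(2-methylphenyl)-3,3-diphenyltetrahydro-1H,3H-pyrrolo[1,2-c][1,3,2]oxazaborole·AlBr3 (20 mol %), CH2Cl2, −78 → −20 °C
Reagents that add atoms: none
Why: Lewis-acid-catalysed allenoate–alkene [2+2] cycloaddition: the activated allenoate bonds through its central carbon to the alkene CH and closes from its CH2 terminus onto the tertiary carbon, which puts the gem-dimethyl group next to the ring CH2, while the chiral catalyst selects the alkene face and sets the ring CH that becomes C1′.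

Step 11
Reactants: 15 cyclobutylidene trifluoroethyl ester
Product: 17 methyl 2-[(2S)-2-(2-hydroxyethyl)-3,3-dimethylcyclobutylidene]acetate, via silyl ether methyl ester 16 (not isolated)
Conditions: K2CO3 (cat.), MeOH, 0 °C → rt; then CSA, rt
Reagents that add atoms: methanol, CO
Why: Base-catalysed transesterification of the activated trifluoroethyl ester followed by acid-catalysed methanolysis of the primary silyl ether; running the basic stage before the hydroxyl is freed avoids intramolecular oxa-Michael addition.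

Step 12
Reactants: 17 methyl 2-[(2S)-2-(2-hydroxyethyl)-3,3-dimethylcyclobutylidene]acetate
Product: 18 methyl 2-[(1R,2R)-2-(2-hydroxyethyl)-3,3-dimethylcyclobutyl]acetate
Conditions: H2 (1 atm), [Ir(cod)(PCy3)(py)]PF6 (5 mol %), CH2Cl2, rt
Reagents that add atoms: none
Why: Hydroxyl-directed homogeneous hydrogenation: the primary alcohol binds the cationic iridium centre and hydrogen is delivered to the exocyclic alkene from the face of the hydroxyethyl arm, so the acetate arm ends trans to it and C9′ is set.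

Step 13
Reactants: 18 methyl 2-[(1R,2R)-2-(2-hydroxyethyl)-3,3-dimethylcyclobutyl]acetate
Product: 22 methyl 2-[(1S,2R)-2-(2-hydroxyethyl)-3,3-dimethylcyclobutyl]prop-2-enoate, via dilithio dianion 19 (not isolated), via Mannich base 20 (not isolated), via methiodide 21 (not isolated)
Conditions: LiN(iPr)2 (2.2 equiv), THF, −78 °C; Me2N=CH2+ I−, −78 → 0 °C; then MeI, MeOH, rt; then DBU, CH2Cl2, rt
Reagents that add atoms: N,N-dimethylmethyleneiminium iodide, C=[N+](C)C.[I-]
Why: α-Methylenation by Mannich reaction of the ester enolate with the iminium salt and Hofmann-type elimination of the quaternised amine; the alkoxide is a spectator and the ring stereocentres are not touched.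

Step 14
Reactants: 22 methyl 2-[(1S,2R)-2-(2-hydroxyethyl)-3,3-dimethylcyclobutyl]prop-2-enoate
Product: 23 methyl 2-[(1S,2R)-2-(2-iodoethyl)-3,3-dimethylcyclobutyl]prop-2-enoate
Conditions: I2, PPh3, imidazole, CH2Cl2, 0 °C
Reagents that add atoms: iodine, II
Why: Appel-type iodination (Garegg–Samuelsson conditions) converts the primary alcohol into the iodide by SN2 on the alkoxyphosphonium ion; the phosphine is pre-complexed with iodine so that it does not add to the acrylate.

Step 15
Reactants: 23 methyl 2-[(1S,2R)-2-(2-iodoethyl)-3,3-dimethylcyclobutyl]prop-2-enoate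
Product: 24 2-[(1S,2R)-2-(2-iodoethyl)-3,3-dimethylcyclobutyl]prop-2-en-1-ol
Conditions: iBu2AlH, CH2Cl2, −78 °C
Reagents that add atoms: none
Why: 1,2-Reduction of the α-substituted acrylate by the aluminium hydride gives the 2-substituted allyl alcohol, the primary iodide being inert at −78 °C.

Step 16
Reactants: 24 2-[(1S,2R)-2-(2-iodoethyl)-3,3-dimethylcyclobutyl]prop-2-en-1-ol
Product: 25 tert-butyl({2-[(1S,2R)-2-(2-iodoethyl)-3,3-dimethylcyclobutyl]prop-2-en-1-yl}oxy)diphenylsilane
Conditions: tBuPh2SiCl, imidazole, CH2Cl2, rt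
Reagents that add atoms: tert-butyl(chloro)diphenylsilane, CC(C)(C)[Si](Cl)(c1ccccc1)c1ccccc1
Why: Silylation gives an allylic ether that should survive the enolate, the Lewis acid and the sulfur oxidation that follow.

Step 17
Reactants: 10 cis-fused lactone; 25 cyclobutane iodide
Product: 27 (3S)-7a-{2-[(1R,4S)-4-(3-{[tert-butyl(diphenyl)silyl]oxy}prop-1-en-2-yl)-2,2-dimethylcyclobutyl]ethyl}-3-(MenO)-6-methyl-7-(LabCH2)-3a,4,7,7a-tetrahydro-2-benzofuran-1(3H)-one (cis-fused; new chain on the face of H-3a/H-7), via lithium enolate 26 (not isolated)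
Conditions: LiN(iPr)2, THF, −78 °C; then 25, DMPU, −78 → −20 °C
Reagents that add atoms: none
Why: SN2 alkylation of the lithium lactone enolate by the unhindered primary iodide: the electrophile enters on the convex face (the face of H-5′, anti to the cyclohexene ring bond C5′–C15 and to the C11 arm), which keeps the lactone cis-fused and sets quaternary C4′ with C3′ trans to both C6′ and C11.

Step 18
Reactants: 27 alkylated lactone
Product: 29 methyl 6-[bis(phenylthio)methyl]-1-{2-[(1R,4S)-4-(3-{[tert-butyl(diphenyl)silyl]oxy}prop-1-en-2-yl)-2,2-dimethylcyclobutyl]ethyl}-3-methyl-2-(LabCH2)cyclohex-3-ene-1-carboxylate (CO2Me cis to the 2- and 6-substituents; C12/C4′/C5′ as in 35), via carboxylic acid 28 (not isolated)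
Conditions: PhSH, BF3·OEt2 (cat.), CH2Cl2, −20 °C; then Me3SiCHN2, PhMe–MeOH, 0 °C
Reagents that add atoms: thiophenol, Sc1ccccc1; (trimethylsilyl)diazomethane, C[Si](C)(C)C=[N+]=[N-]
Why: Lewis-acid transthioacetalisation of the γ-alkoxylactone (a masked aldehyde–acid) opens the ring through the oxocarbenium and thionium ions to the bis(phenylthio)acetal and the C14′ acid without freeing the epimerisable C5′ aldehyde, and the diazo reagent then methylates the hindered acid.

Step 19
Reactants: 29 bis(phenylthio)acetal diester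
Product: 30 methyl 6-[bis(phenylsulfonyl)methyl]-1-{2-[(1R,4S)-4-(3-{[tert-butyl(diphenyl)silyl]oxy}prop-1-en-2-yl)-2,2-dimethylcyclobutyl]ethyl}-3-methyl-2-(LabCH2)cyclohex-3-ene-1-carboxylate (configuration as 29)
Conditions: H2O2 (30 % aq.), (NH4)6Mo7O24·4H2O (cat.), EtOH–THF, 0 °C → rt
Reagents that add atoms: hydrogen peroxide, OO
Why: Molybdate-catalysed peroxide oxidation is chemoselective for sulfur (sulfide to sulfone) over unactivated tri- and 1,1-disubstituted alkenes, which no longer carry a free allylic hydroxyl.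

Step 20
Reactants: 30 silyl ether bis-sulfone
Product: 31 methyl 6-[bis(phenylsulfonyl)methyl]-1-{2-[(1R,4S)-4-(3-hydroxyprop-1-en-2-yl)-2,2-dimethylcyclobutyl]ethyl}-3-methyl-2-(LabCH2)cyclohex-3-ene-1-carboxylate (configuration as 29)
Conditions: Bu4NF, AcOH, THF, rt
Reagents that add atoms: none
Why: Fluoride desilylation, buffered with acetic acid so that the acidic bis-sulfone is not held as its carbanion, frees the allylic alcohol.

Step 21
Reactants: 31 allylic alcohol bis-sulfone
Product: 32 methyl 6-[bis(phenylsulfonyl)methyl]-1-{2-[(1R,4S)-4-{3-[(methoxycarbonyl)oxy]prop-1-en-2-yl}-2,2-dimethylcyclobutyl]ethyl}-3-methyl-2-(LabCH2)cyclohex-3-ene-1-carboxylate (configuration as 29)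
Conditions: ClCO2Me, pyridine, CH2Cl2, 0 °C
Reagents that add atoms: methyl chloroformate, COC(=O)Cl
Why: O-Acylation of the primary allylic alcohol gives the methyl carbonate; pyridine is too weak a base to deprotonate the bis-sulfone, so C-acylation is not expected.

Step 22
Reactants: 32 seco allylic carbonate
Product: 33 6′,6′-bis(phenylsulfonyl) derivative of the dimethyl ester of 35
Conditions: Pd2(dba)3·CHCl3 (5 mol %), P(OiPr)3 (40 mol %), THF, 65 °C, syringe-pump addition of 32 (final 1 mM)
Reagents that add atoms: none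
Why: Zerovalent palladium ionises the allylic methyl carbonate with loss of CO2, the methoxide so released deprotonates the C6′ bis-sulfone, and the carbanion attacks a CH2 terminus of the cationic η3-2-substituted allyl complex to form C6′–C7′ and return the catalyst. The closest known reaction is the Tsuji–Trost allylic alkylation under neutral carbonate conditions, as used for medium- and large-ring carbocyclisation with bis(phenylsulfonyl)methyl nucleophiles. The nine-membered ring closes with the tether entering the allyl at its central carbon C8′, so the ring takes up the attacked terminus and C8′ and leaves the other terminus as the exocyclic methylene C15′. No stereocentre is created, because C6′ carries two identical sulfonyl groups and both allyl termini are CH2. The step needs ring closure over oligomerisation and has no regiochemical demand: the two termini are equivalent, no smaller ring can form from a centrally tethered allyl, nucleophile and electrophile exist only after ionisation and at low stationary concentration, and the trans-cyclobutane with the trans-disposed C3′ and C6′ arms on the cyclohexene holds the two ends near each other. The small, electron-poor phosphite ligand is chosen to keep the allyl complex electrophilic and uncrowded for the hindered C6′ carbanion.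

Step 23
Reactants: 33 cyclised bis-sulfone
Product: 34 dimethyl ester of 35
Conditions: Mg, MeOH, 50 °C
Reagents that add atoms: none
Why: Reductive desulfonylation by electron transfer from magnesium in methanol removes both phenylsulfonyl groups as sulfinate, each carbanion being protonated by the solvent, while isolated alkenes and the hindered esters are inert.

Step 24
Reactants: 34 dimethyl ester of 35
Product: 35 CNP0330729.1 (the diacid)
Conditions: LiSPr, HMPA, 50 °C; then aq. HCl
Reagents that add atoms: none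
Why: SN2 demethylation of both hindered methyl esters by thiolate (attack at the methyl carbon avoids the shielded acyl carbons at C19 and C14′), and acidification gives the diacid without touching the acid-sensitive alkenes under forcing hydrolysis.

**Compound list**

1 | trans-communic acid, (12E)-labda-8(17),12,14-trien-19-oic acid (4S,5R,9S,10R) | C=C/C(C)=C/C[C@H]1C(=C)CC[C@@H]2[C@]1(C)CCC[C@]2(C)C(=O)O | starting material
2 | methyl trans-communate | C=C/C(C)=C/C[C@H]1C(=C)CC[C@@H]2[C@]1(C)CCC[C@]2(C)C(=O)OC | intermediate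
3 | methyl 12-oxo-13,14,15,16-tetranorlabd-8(17)-en-19-oate | O=CC[C@H]1C(=C)CC[C@@H]2[C@]1(C)CCC[C@]2(C)C(=O)OC | intermediate
4 | 3-(triphenylphosphoranylidene)butan-2-one | CC(=O)C(C)=P(c1ccccc1)(c1ccccc1)c1ccccc1 | starting material
5 | methyl (12E)-14-oxolabda-8(17),12-dien-19-oate | CC(=O)/C(C)=C/C[C@H]1C(=C)CC[C@@H]2[C@]1(C)CCC[C@]2(C)C(=O)OC | intermediate
6 | methyl (12E)-14-(triethylsilyloxy)labda-8(17),12,14-trien-19-oate | C=C(O[Si](CC)(CC)CC)/C(C)=C/C[C@H]1C(=C)CC[C@@H]2[C@]1(C)CCC[C@]2(C)C(=O)OC | intermediate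
7 | (5S)-5-{[(1S,2R,5S)-5-methyl-2-(propan-2-yl)cyclohexyl]oxy}furan-2(5H)-one | O=C1C=C[C@@H](O[C@H]2C[C@@H](C)CC[C@@H]2C(C)C)O1 | starting material
8 | (3S)-3-(MenO)-6-methyl-7-(LabCH2)-5-(triethylsilyloxy)-3a,4,7,7a-tetrahydro-2-benzofuran-1(3H)-one; cis-fused, H-3a/H-7a/H-7 and 3-OMen on one face | O=C1O[C@H](O[C@H]2C[C@@H](C)CC[C@@H]2C(C)C)[C@H]3CC(O[Si](CC)(CC)CC)=C(C)[C@@H](C[C@H]4C(=C)CC[C@@H]5[C@]4(C)CCC[C@]5(C)C(=O)OC)[C@@H]13 | intermediate
9 | 5-(trifluoromethanesulfonyloxy) analogue of 8 (enol triflate, same configuration) | O=C1O[C@H](O[C@H]2C[C@@H](C)CC[C@@H]2C(C)C)[C@H]3CC(OS(=O)(=O)C(F)(F)F)=C(C)[C@@H](C[C@H]4C(=C)CC[C@@H]5[C@]4(C)CCC[C@]5(C)C(=O)OC)[C@@H]13 | intermediate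
10 | (3S)-3-(MenO)-6-methyl-7-(LabCH2)-3a,4,7,7a-tetrahydro-2-benzofuran-1(3H)-one; configuration as 8 | O=C1O[C@H](O[C@H]2C[C@@H](C)CC[C@@H]2C(C)C)[C@H]3CC=C(C)[C@@H](C[C@H]4C(=C)CC[C@@H]5[C@]4(C)CCC[C@]5(C)C(=O)OC)[C@@H]13 | intermediate
11 | 4-methylpent-3-en-1-ol | CC(C)=CCCO | starting material
12 | tert-butyl(dimethyl)[(4-methylpent-3-en-1-yl)oxy]silane | CC(C)=CCCO[Si](C)(C)C(C)(C)C | intermediate
13 | buta-2,3-dienoic acid | C=C=CC(=O)O | starting material
14 | 2,2,2-trifluoroethyl buta-2,3-dienoate | C=C=CC(=O)OCC(F)(F)F | intermediate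
15 | 2,2,2-trifluoroethyl 2-[(2S)-2-(2-{[tert-butyl(dimethyl)silyl]oxy}ethyl)-3,3-dimethylcyclobutylidene]acetate (alkene geometry of no consequence) | CC(C)(C)[Si](C)(C)OCC[C@@H]1C(=CC(=O)OCC(F)(F)F)CC1(C)C | intermediate
16 | methyl 2-[(2S)-2-(2-{[tert-butyl(dimethyl)silyl]oxy}ethyl)-3,3-dimethylcyclobutylidene]acetate | CC(C)(C)[Si](C)(C)OCC[C@@H]1C(=CC(=O)OC)CC1(C)C | intermediate
17 | methyl 2-[(2S)-2-(2-hydroxyethyl)-3,3-dimethylcyclobutylidene]acetate | OCC[C@@H]1C(=CC(=O)OC)CC1(C)C | intermediate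
18 | methyl 2-[(1R,2R)-2-(2-hydroxyethyl)-3,3-dimethylcyclobutyl]acetate (trans) | OCC[C@@H]1[C@@H](CC(=O)OC)CC1(C)C | intermediate
19 | dilithium alkoxide–ester enolate of 18 | [Li+].[Li+].[O-]CC[C@@H]1[C@@H](C=C([O-])OC)CC1(C)C | intermediate
20 | methyl 3-(dimethylamino)-2-[(1S,2R)-2-(2-hydroxyethyl)-3,3-dimethylcyclobutyl]propanoate (C-2 epimers) | OCC[C@@H]1[C@@H](C(CN(C)C)C(=O)OC)CC1(C)C | intermediate
21 | trimethylammonium iodide (methiodide) of 20 | OCC[C@@H]1[C@@H](C(C[N+](C)(C)C)C(=O)OC)CC1(C)C.[I-] | intermediate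
22 | methyl 2-[(1S,2R)-2-(2-hydroxyethyl)-3,3-dimethylcyclobutyl]prop-2-enoate | OCC[C@@H]1[C@@H](C(=C)C(=O)OC)CC1(C)C | intermediate
23 | methyl 2-[(1S,2R)-2-(2-iodoethyl)-3,3-dimethylcyclobutyl]prop-2-enoate | ICC[C@@H]1[C@@H](C(=C)C(=O)OC)CC1(C)C | intermediate
24 | 2-[(1S,2R)-2-(2-iodoethyl)-3,3-dimethylcyclobutyl]prop-2-en-1-ol | ICC[C@@H]1[C@@H](C(=C)CO)CC1(C)C | intermediate
25 | tert-butyl({2-[(1S,2R)-2-(2-iodoethyl)-3,3-dimethylcyclobutyl]prop-2-en-1-yl}oxy)diphenylsilane | ICC[C@@H]1[C@@H](C(=C)CO[Si](c2ccccc2)(c2ccccc2)C(C)(C)C)CC1(C)C | intermediate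
26 | lithium enolate of lactone 10 (C4′=C14′ enolate) | [Li+].[O-]C1=C2[C@H](C[C@H]3C(=C)CC[C@@H]4[C@]3(C)CCC[C@]4(C)C(=O)OC)C(C)=CC[C@@H]2[C@@H](O[C@H]5C[C@@H](C)CC[C@@H]5C(C)C)O1 | intermediate
27 | 7a-alkylated lactone: 10 carrying at C7a (C4′) the 2-[(1R,4S)-4-(3-{[tert-butyl(diphenyl)silyl]oxy}prop-1-en-2-yl)-2,2-dimethylcyclobutyl]ethyl chain on the face of H-3a/H-7; cis-fused | O=C1O[C@H](O[C@H]2C[C@@H](C)CC[C@@H]2C(C)C)[C@H]3CC=C(C)[C@@H](C[C@H]4C(=C)CC[C@@H]5[C@]4(C)CCC[C@]5(C)C(=O)OC)[C@@]13CC[C@@H]6[C@@H](C(=C)CO[Si](c7ccccc7)(c7ccccc7)C(C)(C)C)CC6(C)C | intermediate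
28 | 6-[bis(phenylthio)methyl]-1-{2-[(1R,4S)-4-(3-{[tert-butyl(diphenyl)silyl]oxy}prop-1-en-2-yl)-2,2-dimethylcyclobutyl]ethyl}-3-methyl-2-(LabCH2)cyclohex-3-ene-1-carboxylic acid; CO2H cis to the 2- and 6-substituents | C(Sc1ccccc1)(Sc1ccccc1)[C@H]2CC=C(C)[C@@H](C[C@H]3C(=C)CC[C@@H]4[C@]3(C)CCC[C@]4(C)C(=O)OC)[C@]2(C(=O)O)CC[C@@H]5[C@@H](C(=C)CO[Si](c6ccccc6)(c6ccccc6)C(C)(C)C)CC5(C)C | intermediate
29 | methyl ester of 28 | C(Sc1ccccc1)(Sc1ccccc1)[C@H]2CC=C(C)[C@@H](C[C@H]3C(=C)CC[C@@H]4[C@]3(C)CCC[C@]4(C)C(=O)OC)[C@]2(C(=O)OC)CC[C@@H]5[C@@H](C(=C)CO[Si](c6ccccc6)(c6ccccc6)C(C)(C)C)CC5(C)C | intermediate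
30 | bis(phenylsulfonyl) analogue of 29 (C6′ bis-sulfone, silyl ether) | C(S(=O)(=O)c1ccccc1)(S(=O)(=O)c1ccccc1)[C@H]2CC=C(C)[C@@H](C[C@H]3C(=C)CC[C@@H]4[C@]3(C)CCC[C@]4(C)C(=O)OC)[C@]2(C(=O)OC)CC[C@@H]5[C@@H](C(=C)CO[Si](c6ccccc6)(c6ccccc6)C(C)(C)C)CC5(C)C | intermediate
31 | allylic alcohol from 30 (C7′–OH) | C(S(=O)(=O)c1ccccc1)(S(=O)(=O)c1ccccc1)[C@H]2CC=C(C)[C@@H](C[C@H]3C(=C)CC[C@@H]4[C@]3(C)CCC[C@]4(C)C(=O)OC)[C@]2(C(=O)OC)CC[C@@H]5[C@@H](C(=C)CO)CC5(C)C | intermediate
32 | seco allylic methyl carbonate with C6′ bis-sulfone and C14′/C19 methyl esters (precursor of the key step) | C(S(=O)(=O)c1ccccc1)(S(=O)(=O)c1ccccc1)[C@H]2CC=C(C)[C@@H](C[C@H]3C(=C)CC[C@@H]4[C@]3(C)CCC[C@]4(C)C(=O)OC)[C@]2(C(=O)OC)CC[C@@H]5[C@@H](C(=C)COC(=O)OC)CC5(C)C | intermediate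
33 | 6′,6′-bis(phenylsulfonyl) dimethyl ester of 35 (full skeleton) | C=C1CC(S(=O)(=O)c2ccccc2)(S(=O)(=O)c2ccccc2)[C@H]2CC=C(C)[C@@H](C[C@H]3C(=C)CC[C@@H]4[C@]3(C)CCC[C@]4(C)C(=O)OC)[C@]2(C(=O)OC)CC[C@@H]2[C@@H]1CC2(C)C | intermediate
34 | dimethyl ester of 35 | C=C1CC[C@H]2CC=C(C)[C@@H](C[C@H]3C(=C)CC[C@@H]4[C@]3(C)CCC[C@]4(C)C(=O)OC)[C@]2(C(=O)OC)CC[C@@H]2[C@@H]1CC2(C)C | intermediate
35 | CNP0330729.1, the C14′,C19-diacid | C=C1CC[C@H]2CC=C(C)[C@@H](C[C@H]3C(=C)CC[C@@H]4[C@]3(C)CCC[C@]4(C)C(=O)O)[C@]2(C(=O)O)CC[C@@H]2[C@@H]1CC2(C)C | target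

**Step count and risks**

Total: 24 steps. Longest linear sequence: 16 steps (step 8, then steps 10 to 24, from alkenol 11); the labdane branch from 1 is 15 steps.

Most likely to fail, step 22. The C6′ carbanion is flanked by the C5′ methine and the quaternary C4′, so its attack on the ligated allyl complex may be too slow, and the ionised substrate would then be lost to oligomerisation or to capture by methoxide. The fallback abandons metal-mediated ionisation and closes the same bond by direct displacement on an unligated allylic halide. It sets out from alcohol 31, which with CBr4 and PPh3 in CH2Cl2 at 0 °C should give the allylic bromide F1. Slow addition of this bromide to Cs2CO3 in DMF at 40 °C under high dilution should give intramolecular alkylation of the bis-sulfonyl carbanion (SN2 or SN2′, which lead to the same ring) and return to the route at compound 33.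

Second, step 12. The hydroxyl is bis-homoallylic to the alkene and may bind iridium too weakly, in which case hydrogen would be delivered from the open face and facial selectivity would favour the cis-cyclobutane. The fallback sets C9′ by thermodynamic control instead of by delivery of hydrogen. It sets out from compound 15:
- iBu2AlH reduces the ester to the allylic alcohol F2, which is silylated (tBuPh2SiCl, imidazole) to the bis-silyl ether F3.
- Hydroboration (BH3·THF at 0 °C, then H2O2/NaOH) places oxygen on C8′ and gives the cis alcohol F4.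
- Dess–Martin oxidation gives the cis ketone F5, in which C9′ is α to the carbonyl; DBU in CH2Cl2 should equilibrate it to the more stable trans ketone F6.
- Wittig methylenation (Ph3P=CH2, THF) gives the diene F7; PPTS in MeOH removes only the primary tert-butyldimethylsilyl group to give the alcohol F8.
- Iodination (I2, PPh3, imidazole) returns to the route at compound 25.

Third, step 17. Quaternisation of the tertiary lactone enolate by an unactivated primary iodide may be slow, so proton transfer, E2 elimination of the iodide or decomposition of the enolate on warming could take over. The fallback makes the C3′–C4′ bond by carbonyl addition, which is far less sensitive to crowding at the enolate carbon, and then removes the oxygen. It sets out from iodide 25 and lactone 10: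
- Trimethylamine N-oxide in DMSO at 50 °C should oxidise the iodide to the aldehyde F9.
- The lithium enolate 26 of lactone 10, made as in step 17, should add to this aldehyde at −78 °C from the same convex face to give the aldol F10 (C3′ carbinol epimers).
- Phenyl chlorothionoformate and DMAP give the thionocarbonate F11.
- Barton–McCombie deoxygenation (Bu3SnH, AIBN, PhH, 80 °C) returns to the route at compound 27.

**Further compounds**

F1 | step 22 | allylic bromide corresponding to alcohol 31 (C7′–Br) | C(S(=O)(=O)c1ccccc1)(S(=O)(=O)c1ccccc1)[C@H]2CC=C(C)[C@@H](C[C@H]3C(=C)CC[C@@H]4[C@]3(C)CCC[C@]4(C)C(=O)OC)[C@]2(C(=O)OC)CC[C@@H]5[C@@H](C(=C)CBr)CC5(C)C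
F2 | step 12 | 2-[(2S)-2-(2-{[tert-butyl(dimethyl)silyl]oxy}ethyl)-3,3-dimethylcyclobutylidene]ethan-1-ol | CC(C)(C)[Si](C)(C)OCC[C@@H]1C(=CCO)CC1(C)C
F3 | step 12 | tert-butyldiphenylsilyl ether of F2 | CC(C)(C)[Si](C)(C)OCC[C@@H]1C(=CCO[Si](c2ccccc2)(c2ccccc2)C(C)(C)C)CC1(C)C
F4 | step 12 | cis-1-[2-(2-{[tert-butyl(dimethyl)silyl]oxy}ethyl)-3,3-dimethylcyclobutyl]-2-{[tert-butyl(diphenyl)silyl]oxy}ethan-1-ol (carbinol epimers) | CC(C)(C)[Si](C)(C)OCC[C@@H]1[C@H](C(O)CO[Si](c2ccccc2)(c2ccccc2)C(C)(C)C)CC1(C)C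
F5 | step 12 | cis ketone from F4 | CC(C)(C)[Si](C)(C)OCC[C@@H]1[C@H](C(=O)CO[Si](c2ccccc2)(c2ccccc2)C(C)(C)C)CC1(C)C
F6 | step 12 | trans ketone (C9′ epimer of F5) | CC(C)(C)[Si](C)(C)OCC[C@@H]1[C@@H](C(=O)CO[Si](c2ccccc2)(c2ccccc2)C(C)(C)C)CC1(C)C
F7 | step 12 | tert-butyl({2-[(1S,2R)-2-(2-{[tert-butyl(dimethyl)silyl]oxy}ethyl)-3,3-dimethylcyclobutyl]prop-2-en-1-yl}oxy)diphenylsilane | CC(C)(C)[Si](C)(C)OCC[C@@H]1[C@@H](C(=C)CO[Si](c2ccccc2)(c2ccccc2)C(C)(C)C)CC1(C)C
F8 | step 12 | 2-[(1R,4S)-4-(3-{[tert-butyl(diphenyl)silyl]oxy}prop-1-en-2-yl)-2,2-dimethylcyclobutyl]ethan-1-ol | OCC[C@@H]1[C@@H](C(=C)CO[Si](c2ccccc2)(c2ccccc2)C(C)(C)C)CC1(C)C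
F9 | step 17 | 2-[(1R,4S)-4-(3-{[tert-butyl(diphenyl)silyl]oxy}prop-1-en-2-yl)-2,2-dimethylcyclobutyl]acetaldehyde | O=CC[C@@H]1[C@@H](C(=C)CO[Si](c2ccccc2)(c2ccccc2)C(C)(C)C)CC1(C)C
F10 | step 17 | aldol of lactone 10 with F9 (3′-hydroxy analogue of 27) | O=C1O[C@H](O[C@H]2C[C@@H](C)CC[C@@H]2C(C)C)[C@H]3CC=C(C)[C@@H](C[C@H]4C(=C)CC[C@@H]5[C@]4(C)CCC[C@]5(C)C(=O)OC)[C@@]13C(O)C[C@@H]6[C@@H](C(=C)CO[Si](c7ccccc7)(c7ccccc7)C(C)(C)C)CC6(C)C
F11 | step 17 | O-phenyl thionocarbonate of F10 | O=C1O[C@H](O[C@H]2C[C@@H](C)CC[C@@H]2C(C)C)[C@H]3CC=C(C)[C@@H](C[C@H]4C(=C)CC[C@@H]5[C@]4(C)CCC[C@]5(C)C(=O)OC)[C@@]13C(OC(=S)Oc8ccccc8)C[C@@H]6[C@@H](C(=C)CO[Si](c7ccccc7)(c7ccccc7)C(C)(C)C)CC6(C)C
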